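**Remarks on the chemistry.** The SMILES has no stereodescriptor and the molecule has no stereogenic element, so no stereocentre has to be set. Rings are lettered A to H in the order of the SMILES string. Compounds 1, 2, 6, 15, 20, 21, 25 and 29 are taken as catalogue chemicals. In names, Ar(D) is the aryl group of phenol 14 bonded through D4, and Ar(F) is the aryl group of phenol 28 bonded through F1.

## Analysis of the target

The target (C48H34O28) is a linear chain of eight benzene rings A to H joined only by seven diaryl ether oxygens, with twenty-one free phenolic hydroxyls and no ring-to-ring C–C bond. Rings A, B, D, F and H are 1,2,3,5-tetraoxygenated. Rings C, E and G are pentaoxygenated, each with two neighbouring aryloxy groups, three neighbouring hydroxyls and one C–H. Atom labels used below: in ring E, E1 carries the oxygen to ring D, E2 the oxygen to ring F, E3 is the C–H, and E4, E5, E6 carry OH (E6 next to E1); in ring D, D1 carries the oxygen to ring C and D4 the oxygen to ring E, between the hydroxylated D3 and D5; in ring F, F1 carries the oxygen to ring E. There is no stereocentre and no stable axis, so the problem is purely constitutional: which oxygen sits on which carbon, with no symmetry to exploit. The feature that dictates the plan is the central ether oxygen between D4 and E1: it has four ortho oxygen substituents (D3, D5, E2, E6), the situation in which Ullmann coupling and nucleophilic aromatic substitution are at their worst. The B–O–C ether has three ortho substituents and is the second hardest. The pyrogallol and hydroxyquinol units oxidise readily in air, especially under base, so the free phenols must be released last, under acid and inert gas.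

## Retrosynthetic reasoning

**40 to 39.** All twenty-one hydroxyls are traced back to twenty methyl ethers and one free phenol (E4) in 39. Methyl ethers are chosen because every building block is a catalogue methyl ether and because they survive carbonate bases, peracid, organolithium reagents and 110 °C. The forward step is one Lewis-acid demethylation.

**39 to 19 and 34 (key disconnection).** Ring E itself is cut, not one of its ether bonds: the bonds E1–E2, E3–E4 and E4–E5 are disconnected. Four ring carbons (E4, E1, E6, E5) come from the squarate-derived cyclobutenone 19, which already carries the ring-D oxygen on the future E1. The other two (E2, E3) come from the aryl ethynyl ether 34, which already carries the ring-F oxygen on the future E2. The cut is made here because it removes the D4–O–E1 aryl C–O coupling from the problem altogether and because ring E is in the middle, so a tetramer and a trimer are joined as the ring forms. The forward reaction must deliver the two aryloxy groups on neighbouring carbons, the C–H at E3 and the free hydroxyl at E4.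

**19 to 14 and 15.** The cyclobutenone is traced through hydroxy ketone 18 and the mixed squarate 17 to phenol 14 and the dichloride 15. The hindered D4 oxygen is thus engaged in a vinylogous acylation, which tolerates two ortho methoxy groups, instead of an arylation. The forward sequence must reduce only the carbonyl next to the methoxy-bearing carbon of 17, because this fixes which cyclobutenone carbon carries the aryloxy group.

**34 to 28 and 29.** The ethynyl ether is cut at the O–C(sp) bond and traced through the dichlorovinyl ether 31 to phenol 28 and 29. F1 is flanked by two hydrogens, so this oxygen is the most accessible of the trimer.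

**14 to 1, 2 and 8.** The three ether bonds of the A–D tetramer are cut so that each ring is introduced as a fluorobenzaldehyde (2 twice, 8 once). In each, the formyl group activates the fluoride for substitution and then becomes the next phenolic oxygen by peracid oxidation. No protecting-group step is needed and the D4 hydroxyl appears exactly when it is wanted. Aldehyde 8 is traced to 6 by ortho-lithiation.

**28 to 20, 21 and 25.** The two ether bonds of the F–H trimer are cut next to formyl-bearing bromoarenes 21 and 25. Copper-catalysed coupling is used here because the bromide of 25 is meta to its formyl group and cannot be activated for substitution. Again each formyl group is the next phenolic oxygen.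

## Alternatives that were turned down

**Alternative 1:** The textbook disconnection cuts every ether oxygen in turn and rebuilds the chain by seven copper-mediated Ullmann couplings of permethylated phenols with permethylated bromoarenes; the central coupling would join phenol 14 to the tetramer bromide A1 (bromine at E1). It was turned down because that coupling must form the tetra-ortho-substituted D4–O–E1 ether from a di-ortho-substituted phenoxide and a di-ortho-substituted, very electron-rich bromide, where reductive loss of bromine is expected to dominate. Each bromide also needs a regioselective halogenation on rings with several activated positions. The count of couplings plus halogenations exceeds the present route, with the greatest risk at the latest and most valuable stage.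

**Alternative 2:** A biomimetic oxidative C–O coupling would cut the E2–O bond and form it by conjugate addition of phenol 28 to the ortho-quinone A2 (3-methoxy-4-[Ar(D)-oxy]-1,2-benzoquinone), followed by reduction. It was turned down for three reasons. The catechol behind A2 already contains the D4–O–E1 ether, so the hardest bond is not addressed. The aryloxy-bearing quinone carbon is a vinylogous ester, so addition–elimination there would expel the ring A–D phenoxide and scramble the fragments. The adduct catechol is more electron-rich than A2, so redox exchange would consume the quinone.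

**Alternative 3:** A different benzannulation would add the lithium acetylide 33 to a dialkyl squarate to give the alkynyl carbinol A3 and rearrange it thermally (Moore rearrangement) to the quinone A4. It was turned down because this ring synthesis places its two carbonyl oxygens para to each other, at E1 and E4. After reduction the ring-D aryl group would have to be attached to the E1 hydroxyl, the more hindered of two free hydroxyls. That brings back both the tetra-ortho C–O coupling and a differentiation problem, at the cost of extra steps.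

Key step: step 17

## Route

Step 1
Reactants: 1 2,4,6-trimethoxyphenol; 2 4-fluoro-2,6-dimethoxybenzaldehyde
Product: 3 2,6-dimethoxy-4-(2,4,6-trimethoxyphenoxy)benzaldehyde
Conditions: K2CO3, DMF, 110 °C, argon
Reagents that add atoms: none
Why: Nucleophilic aromatic substitution (addition–elimination) at the fluoride para to the formyl group; this carbon lies between two hydrogens, so the hindered phenoxide of 1 can reach it, and the formyl group is the masked oxygen of ring B.

Step 2
Reactants: 3 2,6-dimethoxy-4-(2,4,6-trimethoxyphenoxy)benzaldehyde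
Product: 5 2,6-dimethoxy-4-(2,4,6-trimethoxyphenoxy)phenol, via aryl formate 4 (not isolated)
Conditions: mCPBA, CH2Cl2, 0 °C to rt; reductive wash; then K2CO3 (cat.), MeOH, rt
Reagents that add atoms: mCPBA, OOC(=O)c1cccc(Cl)c1
Why: Baeyer–Villiger (Dakin-type) oxidation; the electron-rich 2,6-dimethoxyaryl group migrates in preference to hydrogen and the formate is removed by methanolysis.

Step 3
Reactants: 6 5-fluoro-1,2,3-trimethoxybenzene
Product: 8 6-fluoro-2,3,4-trimethoxybenzaldehyde, via aryllithium 7 (not isolated)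
Conditions: n-BuLi, THF, −78 °C; DMF, −78 to 0 °C; aq. HCl
Reagents that add atoms: N,N-dimethylformamide, CN(C)C=O
Why: Directed ortho-lithiation and formylation; the only two ring hydrogens of 6 are equivalent and each lies between fluorine and methoxy, so a single aldehyde can form.

Step 4
Reactants: 5 2,6-dimethoxy-4-(2,4,6-trimethoxyphenoxy)phenol; 8 6-fluoro-2,3,4-trimethoxybenzaldehyde
Product: 9 6-[2,6-dimethoxy-4-(2,4,6-trimethoxyphenoxy)phenoxy]-2,3,4-trimethoxybenzaldehyde
Conditions: Cs2CO3, DMSO, 120 °C, argon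
Reagents that add atoms: none
Why: Addition–elimination at the fluoride ortho to the formyl group, whose other neighbour is only hydrogen; the formyl group is the masked oxygen at the ring-C carbon that will bind ring D. This is the slowest of the substitutions because the phenoxide is di-ortho-substituted and the ring carries three donors.

Step 5
Reactants: 9 6-[2,6-dimethoxy-4-(2,4,6-trimethoxyphenoxy)phenoxy]-2,3,4-trimethoxybenzaldehyde
Product: 11 6-[2,6-dimethoxy-4-(2,4,6-trimethoxyphenoxy)phenoxy]-2,3,4-trimethoxyphenol, via aryl formate 10 (not isolated)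
Conditions: mCPBA, CH2Cl2, 0 °C to rt; reductive wash; then K2CO3 (cat.), MeOH, rt
Reagents that add atoms: mCPBA, OOC(=O)c1cccc(Cl)c1
Why: Baeyer–Villiger oxidation of an aldehyde with ortho and para oxygen donors, then methanolysis of the formate.

Step 6
Reactants: 11 6-[2,6-dimethoxy-4-(2,4,6-trimethoxyphenoxy)phenoxy]-2,3,4-trimethoxyphenol; 2 4-fluoro-2,6-dimethoxybenzaldehyde
Product: 12 4-{6-[2,6-dimethoxy-4-(2,4,6-trimethoxyphenoxy)phenoxy]-2,3,4-trimethoxyphenoxy}-2,6-dimethoxybenzaldehyde
Conditions: Cs2CO3, DMSO, 100 °C, argon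
Reagents that add atoms: none
Why: Same addition–elimination as in step 1: a hindered phenoxide meets the unhindered para-fluoride of 2, and the formyl group is the masked D4 oxygen.

Step 7
Reactants: 12 4-{6-[2,6-dimethoxy-4-(2,4,6-trimethoxyphenoxy)phenoxy]-2,3,4-trimethoxyphenoxy}-2,6-dimethoxybenzaldehyde
Product: 14 4-{6-[2,6-dimethoxy-4-(2,4,6-trimethoxyphenoxy)phenoxy]-2,3,4-trimethoxyphenoxy}-2,6-dimethoxyphenol, via aryl formate 13 (not isolated)
Conditions: mCPBA, CH2Cl2, 0 °C to rt; reductive wash; then K2CO3 (cat.), MeOH, rt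
Reagents that add atoms: mCPBA, OOC(=O)c1cccc(Cl)c1
Why: Baeyer–Villiger oxidation as in step 2; it releases the D4 hydroxyl without any protecting-group step.

Step 8
Reactants: 14 4-{6-[2,6-dimethoxy-4-(2,4,6-trimethoxyphenoxy)phenoxy]-2,3,4-trimethoxyphenoxy}-2,6-dimethoxyphenol; 15 3,4-dichlorocyclobut-3-ene-1,2-dione
Product: 17 3-methoxy-4-[Ar(D)-oxy]cyclobut-3-ene-1,2-dione, via chlorosquarate 16 (not isolated)
Conditions: 15, MeOH (1 equiv), CH2Cl2, −40 °C; then 14, iPr2NEt, 0 °C to rt
Reagents that add atoms: methanol, CO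
Why: Two successive addition–eliminations at the vinylogous acid chloride carbons of 15; the first substitution deactivates the ring towards a second methanolysis, and the hindered D4 oxygen is acylated far more easily than it could be arylated.

Step 9
Reactants: 17 3-methoxy-4-[Ar(D)-oxy]cyclobut-3-ene-1,2-dione
Product: 18 4-hydroxy-3-methoxy-2-[Ar(D)-oxy]cyclobut-2-en-1-one (racemic)
Conditions: LiAlH(OtBu)3, THF, −78 °C
Reagents that add atoms: none
Why: 1,2-Reduction of one squarate carbonyl by a bulky aluminium hydride, as known for dialkyl squarates; the carbonyl that is vinylogous to the weaker donor (aryloxy) and adjacent to the small methoxy-bearing carbon is both more electrophilic and less hindered. The new stereocentre forms as a racemate and is erased in step 17.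

Step 10
Reactants: 18 4-hydroxy-3-methoxy-2-[Ar(D)-oxy]cyclobut-2-en-1-one (racemic)
Product: 19 3,4-dimethoxy-2-[Ar(D)-oxy]cyclobut-2-en-1-one (racemic)
Conditions: MeI, Ag2O, MeCN, rt, dark
Reagents that add atoms: iodomethane, CI
Why: Silver-oxide-mediated O-methylation under nearly neutral conditions caps the acid-labile hydroxycyclobutenone and installs the future E5 oxygen; the stereocentre stays racemic.

Step 11
Reactants: 20 3,4,5-trimethoxyphenol; 21 2-bromo-3,4,5-trimethoxybenzaldehyde
Product: 22 3,4,5-trimethoxy-2-(3,4,5-trimethoxyphenoxy)benzaldehyde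
Conditions: CuI (10 mol %), picolinic acid (20 mol %), K3PO4, DMSO, 90 °C
Reagents that add atoms: none
Why: Ullmann-type diaryl ether coupling catalysed by monovalent copper; the ortho formyl group assists activation of the aryl bromide and phenol 20 has no ortho substituent.

Step 12
Reactants: 22 3,4,5-trimethoxy-2-(3,4,5-trimethoxyphenoxy)benzaldehyde
Product: 24 3,4,5-trimethoxy-2-(3,4,5-trimethoxyphenoxy)phenol, via aryl formate 23 (not isolated)
Conditions: mCPBA, CH2Cl2, 0 °C to rt; reductive wash; then K2CO3 (cat.), MeOH, rt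
Reagents that add atoms: mCPBA, OOC(=O)c1cccc(Cl)c1
Why: Baeyer–Villiger oxidation of an aldehyde with ortho aryloxy and para methoxy donors, then methanolysis.

Step 13
Reactants: 24 3,4,5-trimethoxy-2-(3,4,5-trimethoxyphenoxy)phenol; 25 3-bromo-4,5-dimethoxybenzaldehyde
Product: 26 3,4-dimethoxy-5-[3,4,5-trimethoxy-2-(3,4,5-trimethoxyphenoxy)phenoxy]benzaldehyde
Conditions: CuI (10 mol %), picolinic acid (20 mol %), K3PO4, DMSO, 90 °C
Reagents that add atoms: none
Why: Ullmann-type coupling catalysed by monovalent copper; each partner has only one ortho substituent at the reacting centre.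

Step 14
Reactants: 26 3,4-dimethoxy-5-[3,4,5-trimethoxy-2-(3,4,5-trimethoxyphenoxy)phenoxy]benzaldehyde
Product: 28 3,4-dimethoxy-5-[3,4,5-trimethoxy-2-(3,4,5-trimethoxyphenoxy)phenoxy]phenol, via aryl formate 27 (not isolated)
Conditions: mCPBA, CH2Cl2, 0 °C to rt; reductive wash; then K2CO3 (cat.), MeOH, rt
Reagents that add atoms: mCPBA, OOC(=O)c1cccc(Cl)c1
Why: Baeyer–Villiger oxidation; the para methoxy group makes aryl migration win over hydrogen migration, as in the known conversion of 3,4,5-trialkoxybenzaldehydes into phenols.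

Step 15
Reactants: 28 3,4-dimethoxy-5-[3,4,5-trimethoxy-2-(3,4,5-trimethoxyphenoxy)phenoxy]phenol; 29 trichloroethylene
Product: 31 Ar(F)–O–C(Cl)=CHCl with (E) geometry, via dichloroacetylene 30 (not isolated)
Conditions: K2CO3, DMF, 70 °C
Reagents that add atoms: none
Why: Base-induced loss of HCl from 29 gives dichloroacetylene, to which the phenoxide adds in anti fashion to give the (E)-1,2-dichlorovinyl ether; this is the established entry to aryl ynol ethers.

Step 16
Reactants: 31 Ar(F)–O–C(Cl)=CHCl with (E) geometry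
Product: 34 Ar(F)–O–C≡CH (aryl ethynyl ether), via chloroethynyl ether 32 (not isolated), via lithium acetylide 33 (not isolated)
Conditions: n-BuLi (2.2 equiv), THF, −78 to −40 °C; H2O
Reagents that add atoms: none
Why: Deprotonation and loss of LiCl give the chloroalkyne, lithium–chlorine exchange gives the acetylide, and protonation gives the terminal ynol ether; the basic work-up avoids acid-catalysed hydration.

Step 17
Reactants: 19 3,4-dimethoxy-2-[Ar(D)-oxy]cyclobut-2-en-1-one (racemic); 34 Ar(F)–O–C≡CH (aryl ethynyl ether)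
Product: 39 2,3-dimethoxy-4-[Ar(D)-oxy]-5-[Ar(F)-oxy]phenol, via vinylketene 35 (not isolated), via vinylcyclobutenone 36 (not isolated), via dienylketene 37 (not isolated), via cyclohexadienone 38 (not isolated)
Conditions: toluene, 110 °C, slow addition of 19 to 34 (1.5 equiv), argon
Reagents that add atoms: none
Why: Proposed new method: heating opens 19 by a conrotatory four-electron electrocyclic reaction (methoxy at C4 turning outward) to the vinylketene 35; the ynol ether 34 adds across the ketene C=C in a regiospecific [2+2] cycloaddition, its nucleophilic CH carbon bonding to the ketene carbonyl carbon, to give 36; a second four-electron opening gives the dienylketene 37, which closes ring E by a thermal disrotatory six-electron electrocyclisation to 38, and enolisation gives the phenol 39. The closest known reaction type is the Danheiser benzannulation of cyclobutenones with alkoxy- and silyloxyacetylenes, together with the known thermal opening of squarate-derived 2,3-dialkoxycyclobutenones to oxygenated vinylketenes; new here are a ketene with three oxygen donors and an aryl ynol ether as partner. One ring is closed, the six-membered ring E, by 6π electrocyclisation, with new C–C bonds E3–E4 and E1–E2 and re-formation of E4–E5. No stereocentre is created in the product; the sp3 centres of 19, 36 and 38 are erased on aromatisation. The selectivity required is the head-to-tail orientation of the [2+2] step, which is secured by the polarisation of the ynol ether (oxygen-bearing carbon to the ketene alpha-carbon) and places the ring-F oxygen at E2 next to the ring-D oxygen at E1, hydrogen at E3 and the free hydroxyl at E4. Both ortho positions of ring D carry methoxy groups, so the ketene cannot cyclise onto its own aryloxy group, and slow addition keeps the ketene concentration low against self-condensation.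

Step 18
Reactants: 39 2,3-dimethoxy-4-[Ar(D)-oxy]-5-[Ar(F)-oxy]phenol
Product: 40 CNP0309601.0 (octameric phlorotannin with twenty-one free hydroxyls)
Conditions: BBr3 (40 equiv), CH2Cl2, −78 °C to rt; H2O, argon
Reagents that add atoms: none
Why: Lewis-acid cleavage of all twenty aryl methyl ethers; diaryl ether bonds are inert to BBr3, and the acidic, oxygen-free work-up protects the pyrogallol units.

## Compound list

1 | 2,4,6-trimethoxyphenol | COc1cc(OC)c(O)c(OC)c1 | starting material
2 | 4-fluoro-2,6-dimethoxybenzaldehyde | COc1cc(F)cc(OC)c1C=O | starting material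
3 | 2,6-dimethoxy-4-(2,4,6-trimethoxyphenoxy)benzaldehyde | COc1cc(OC)c(Oc2cc(OC)c(C=O)c(OC)c2)c(OC)c1 | intermediate
4 | 2,6-dimethoxy-4-(2,4,6-trimethoxyphenoxy)phenyl formate | COc1cc(OC)c(Oc2cc(OC)c(OC=O)c(OC)c2)c(OC)c1 | intermediate
5 | 2,6-dimethoxy-4-(2,4,6-trimethoxyphenoxy)phenol | COc1cc(OC)c(Oc2cc(OC)c(O)c(OC)c2)c(OC)c1 | intermediate
6 | 5-fluoro-1,2,3-trimethoxybenzene | COc1cc(F)cc(OC)c1OC | starting material
7 | (6-fluoro-2,3,4-trimethoxyphenyl)lithium | [Li]c1c(F)cc(OC)c(OC)c1OC | intermediate
8 | 6-fluoro-2,3,4-trimethoxybenzaldehyde | COc1cc(F)c(C=O)c(OC)c1OC | intermediate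
9 | 6-[2,6-dimethoxy-4-(2,4,6-trimethoxyphenoxy)phenoxy]-2,3,4-trimethoxybenzaldehyde | COc1cc(OC)c(Oc2cc(OC)c(Oc3cc(OC)c(OC)c(OC)c3C=O)c(OC)c2)c(OC)c1 | intermediate
10 | formate ester of 11 | COc1cc(OC)c(Oc2cc(OC)c(Oc3cc(OC)c(OC)c(OC)c3OC=O)c(OC)c2)c(OC)c1 | intermediate
11 | 6-[2,6-dimethoxy-4-(2,4,6-trimethoxyphenoxy)phenoxy]-2,3,4-trimethoxyphenol | COc1cc(OC)c(Oc2cc(OC)c(Oc3cc(OC)c(OC)c(OC)c3O)c(OC)c2)c(OC)c1 | intermediate
12 | 4-{6-[2,6-dimethoxy-4-(2,4,6-trimethoxyphenoxy)phenoxy]-2,3,4-trimethoxyphenoxy}-2,6-dimethoxybenzaldehyde | COc1cc(OC)c(Oc2cc(OC)c(Oc3cc(OC)c(OC)c(OC)c3Oc3cc(OC)c(C=O)c(OC)c3)c(OC)c2)c(OC)c1 | intermediate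
13 | formate ester of 14 | COc1cc(OC)c(Oc2cc(OC)c(Oc3cc(OC)c(OC)c(OC)c3Oc3cc(OC)c(OC=O)c(OC)c3)c(OC)c2)c(OC)c1 | intermediate
14 | 4-{6-[2,6-dimethoxy-4-(2,4,6-trimethoxyphenoxy)phenoxy]-2,3,4-trimethoxyphenoxy}-2,6-dimethoxyphenol (rings A to D, free OH at D4) | COc1cc(OC)c(Oc2cc(OC)c(Oc3cc(OC)c(OC)c(OC)c3Oc3cc(OC)c(O)c(OC)c3)c(OC)c2)c(OC)c1 | intermediate
15 | 3,4-dichlorocyclobut-3-ene-1,2-dione | O=C1C(=O)C(Cl)=C1Cl | starting material
16 | 3-chloro-4-methoxycyclobut-3-ene-1,2-dione | COC1=C(Cl)C(=O)C1=O | intermediate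
17 | 3-methoxy-4-[Ar(D)-oxy]cyclobut-3-ene-1,2-dione | COc1cc(OC)c(Oc2cc(OC)c(Oc3cc(OC)c(OC)c(OC)c3Oc3cc(OC)c(OC4=C(OC)C(=O)C4=O)c(OC)c3)c(OC)c2)c(OC)c1 | intermediate
18 | 4-hydroxy-3-methoxy-2-[Ar(D)-oxy]cyclobut-2-en-1-one (racemic) | COc1cc(OC)c(Oc2cc(OC)c(Oc3cc(OC)c(OC)c(OC)c3Oc3cc(OC)c(OC4=C(OC)C(O)C4=O)c(OC)c3)c(OC)c2)c(OC)c1 | intermediate
19 | 3,4-dimethoxy-2-[Ar(D)-oxy]cyclobut-2-en-1-one (racemic) | COc1cc(OC)c(Oc2cc(OC)c(Oc3cc(OC)c(OC)c(OC)c3Oc3cc(OC)c(OC4=C(OC)C(OC)C4=O)c(OC)c3)c(OC)c2)c(OC)c1 | intermediate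
20 | 3,4,5-trimethoxyphenol | COc1cc(O)cc(OC)c1OC | starting material
21 | 2-bromo-3,4,5-trimethoxybenzaldehyde | COc1cc(C=O)c(Br)c(OC)c1OC | starting material
22 | 3,4,5-trimethoxy-2-(3,4,5-trimethoxyphenoxy)benzaldehyde | COc1cc(Oc2c(C=O)cc(OC)c(OC)c2OC)cc(OC)c1OC | intermediate
23 | formate ester of 24 | COc1cc(Oc2c(OC=O)cc(OC)c(OC)c2OC)cc(OC)c1OC | intermediate
24 | 3,4,5-trimethoxy-2-(3,4,5-trimethoxyphenoxy)phenol | COc1cc(Oc2c(O)cc(OC)c(OC)c2OC)cc(OC)c1OC | intermediate
25 | 3-bromo-4,5-dimethoxybenzaldehyde | COc1cc(C=O)cc(Br)c1OC | starting material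
26 | 3,4-dimethoxy-5-[3,4,5-trimethoxy-2-(3,4,5-trimethoxyphenoxy)phenoxy]benzaldehyde | COc1cc(Oc2c(Oc3cc(C=O)cc(OC)c3OC)cc(OC)c(OC)c2OC)cc(OC)c1OC | intermediate
27 | formate ester of 28 | COc1cc(Oc2c(Oc3cc(OC=O)cc(OC)c3OC)cc(OC)c(OC)c2OC)cc(OC)c1OC | intermediate
28 | 3,4-dimethoxy-5-[3,4,5-trimethoxy-2-(3,4,5-trimethoxyphenoxy)phenoxy]phenol (rings F to H, free OH at F1) | COc1cc(Oc2c(Oc3cc(O)cc(OC)c3OC)cc(OC)c(OC)c2OC)cc(OC)c1OC | intermediate
29 | trichloroethylene | ClC=C(Cl)Cl | starting material
30 | dichloroacetylene | ClC#CCl | intermediate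
31 | (E)-1,2-dichlorovinyl ether of 28, Ar(F)–O–C(Cl)=CHCl | COc1cc(Oc2c(Oc3cc(O/C(Cl)=C\Cl)cc(OC)c3OC)cc(OC)c(OC)c2OC)cc(OC)c1OC | intermediate
32 | chloroethynyl ether Ar(F)–O–C≡C–Cl | COc1cc(Oc2c(Oc3cc(OC#CCl)cc(OC)c3OC)cc(OC)c(OC)c2OC)cc(OC)c1OC | intermediate
33 | lithium acetylide Ar(F)–O–C≡C–Li | COc1cc(Oc2c(Oc3cc(OC#C[Li])cc(OC)c3OC)cc(OC)c(OC)c2OC)cc(OC)c1OC | intermediate
34 | ethynyl ether Ar(F)–O–C≡CH | COc1cc(Oc2c(Oc3cc(OC#C)cc(OC)c3OC)cc(OC)c(OC)c2OC)cc(OC)c1OC | intermediate
35 | 3,4-dimethoxy-2-[Ar(D)-oxy]buta-1,3-dien-1-one (terminal methoxy trans to C2) | COc1cc(OC)c(Oc2cc(OC)c(Oc3cc(OC)c(OC)c(OC)c3Oc3cc(OC)c(OC(=C=O)/C(OC)=C/OC)c(OC)c3)c(OC)c2)c(OC)c1 | intermediate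
36 | 4-(1,2-dimethoxyethenyl)-4-[Ar(D)-oxy]-3-[Ar(F)-oxy]cyclobut-2-en-1-one (racemic) | COc1cc(OC)c(Oc2cc(OC)c(Oc3cc(OC)c(OC)c(OC)c3Oc3cc(OC)c(OC4(/C(OC)=C/OC)C(=O)C=C4Oc4cc(OC)c(OC)c(Oc5cc(OC)c(OC)c(OC)c5Oc5cc(OC)c(OC)c(OC)c5)c4)c(OC)c3)c(OC)c2)c(OC)c1 | intermediate
37 | 5,6-dimethoxy-4-[Ar(D)-oxy]-3-[Ar(F)-oxy]hexa-1,3,5-trien-1-one (ketene arm and dimethoxyvinyl arm cis on the central double bond) | O=C=C/C(Oc1cc(OC)c(OC)c(Oc2cc(OC)c(OC)c(OC)c2Oc2cc(OC)c(OC)c(OC)c2)c1)=C(Oc1c(OC)cc(Oc2c(Oc3c(OC)cc(Oc4c(OC)cc(OC)cc4OC)cc3OC)cc(OC)c(OC)c2OC)cc1OC)\C(OC)=C\OC | intermediate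
38 | 5,6-dimethoxy-4-[Ar(D)-oxy]-3-[Ar(F)-oxy]cyclohexa-2,4-dien-1-one (racemic) | O=C5C=C(Oc1cc(OC)c(OC)c(Oc2cc(OC)c(OC)c(OC)c2Oc2cc(OC)c(OC)c(OC)c2)c1)C(Oc1c(OC)cc(Oc2c(Oc3c(OC)cc(Oc4c(OC)cc(OC)cc4OC)cc3OC)cc(OC)c(OC)c2OC)cc1OC)=C(OC)C5OC | intermediate
39 | 2,3-dimethoxy-4-[Ar(D)-oxy]-5-[Ar(F)-oxy]phenol (the octamer with twenty OMe and free OH at E4) | COc1cc(OC)c(Oc2cc(OC)c(Oc3cc(OC)c(OC)c(OC)c3Oc3cc(OC)c(Oc4c(Oc5cc(OC)c(OC)c(Oc6cc(OC)c(OC)c(OC)c6Oc6cc(OC)c(OC)c(OC)c6)c5)cc(O)c(OC)c4OC)c(OC)c3)c(OC)c2)c(OC)c1 | intermediate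
40 | CNP0309601.0 | Oc1cc(O)c(Oc2cc(O)c(Oc3cc(O)c(O)c(O)c3Oc3cc(O)c(Oc4c(Oc5cc(O)c(O)c(Oc6cc(O)c(O)c(O)c6Oc6cc(O)c(O)c(O)c6)c5)cc(O)c(O)c4O)c(O)c3)c(O)c2)c(O)c1 | target

## Step count and least certain steps

Total step count: 18. Longest linear sequence: 11 steps (steps 1, 2, 4, 5, 6, 7, 8, 9, 10, 17, 18).

**Step 17 (key step, proposed new method).** The capture of the donor-rich ketene 35 by the only moderately nucleophilic aryl ynol ether 34 may lose against re-closure to 19, ketene self-condensation and O-acylation of the product phenol by the ketene (the last curable by brief methanolysis of the crude product). The fallback uses known chemistry and forms the central ether by coupling. It sets out from 14 and 21 and comes back to the route at 40.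
- Copper-catalysed, formyl-assisted Ullmann coupling of 14 with 21 gives the pentamer aldehyde F1.
- Peracid oxidation and methanolysis give the pentamer phenol F2.
- Addition–elimination of F2 at the para fluoride of 2,4-difluoro-6-methoxybenzaldehyde F3 gives the hexamer fluoroaldehyde F4.
- Substitution of the remaining ortho fluoride by phenol 24 gives the octamer aldehyde F5.
- Peracid oxidation and methanolysis give the octamer phenol F6, which is demethylated under the conditions of step 18 to 40.

This detour has to make the tetra-ortho ether by coupling, which is the weakness the main route avoids.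

**Step 9.** Hydride may be delivered to the wrong carbonyl, or conjugate addition may expel the aryloxide, because the aryl squarate is also a vinylogous aryl ester. The fallback reaches the same ketene without a squarate. It sets out from 14 and comes back to the route at the vinylketene 35.
- Diazo transfer to methyl 4-methoxy-3-oxobutanoate F9 gives methyl 2-diazo-4-methoxy-3-oxobutanoate F10.
- O–H insertion of the carbenoid from F10 into 14, catalysed by Rh2(OAc)4, gives the aryloxy keto ester F11.
- O-methylation of its enol gives the enol ether ester F12; saponification with LiOH gives the acid F13; oxalyl chloride gives the acid chloride F14.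
- Treating F14 with triethylamine in the presence of 34 generates 35 by 1,4-dehydrochlorination.

**Step 4.** Addition–elimination may stall because a di-ortho-substituted phenoxide meets a fluoride para to a methoxy group, and the aldehyde and the electron-rich phenoxide may decompose at the temperature needed. The fallback changes from substitution to copper catalysis with a different ring-C building block. It sets out from 5 and comes back at 9: formylation of 5-bromo-1,2,3-trimethoxybenzene F7 with dichloromethyl methyl ether and TiCl4 gives 6-bromo-2,3,4-trimethoxybenzaldehyde F8, which is coupled with 5 under the CuI and picolinic acid conditions of step 11.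

**Step 16.** Competing ortho-metalation of the methoxy-rich rings by n-BuLi and oligomerisation of the terminal ynol ether on concentration are the likely losses. The fallback carries a silicon cap through the benzannulation. It sets out from the acetylide 33 and comes back at 40: trapping 33 with chlorotrimethylsilane gives the silyl ynol ether F15, benzannulation with 19 under the conditions of step 17 gives the silylated octamer phenol F16 (silicon at E3), and the acid of step 18 removes silicon together with the methyl groups.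

**Step 18.** Incomplete cleavage of some of the twenty methyl ethers and air oxidation of the product during isolation are the likely losses. The fallback isolates the product through a stable derivative. It sets out from 39 and comes back at 40: the crude demethylation product is acetylated with acetic anhydride and pyridine to the henicosaacetate F17, which is purified by chromatography and cleaved by HCl in methanol under argon.

## Further compounds

F1 | step 17 | 3,4,5-trimethoxy-2-[Ar(D)-oxy]benzaldehyde (pentamer aldehyde) | COc1cc(OC)c(Oc2cc(OC)c(Oc3cc(OC)c(OC)c(OC)c3Oc3cc(OC)c(Oc4c(C=O)cc(OC)c(OC)c4OC)c(OC)c3)c(OC)c2)c(OC)c1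
F2 | step 17 | 3,4,5-trimethoxy-2-[Ar(D)-oxy]phenol (pentamer phenol) | COc1cc(OC)c(Oc2cc(OC)c(Oc3cc(OC)c(OC)c(OC)c3Oc3cc(OC)c(Oc4c(O)cc(OC)c(OC)c4OC)c(OC)c3)c(OC)c2)c(OC)c1
F3 | step 17 | 2,4-difluoro-6-methoxybenzaldehyde | COc1cc(F)cc(F)c1C=O
F4 | step 17 | hexamer fluoroaldehyde (ring F with CHO at F4 and fluorine at F5) | COc1cc(OC)c(Oc2cc(OC)c(Oc3cc(OC)c(OC)c(OC)c3Oc3cc(OC)c(Oc4c(Oc5cc(OC)c(C=O)c(F)c5)cc(OC)c(OC)c4OC)c(OC)c3)c(OC)c2)c(OC)c1
F5 | step 17 | octamer aldehyde (CHO at F4) | COc1cc(OC)c(Oc2cc(OC)c(Oc3cc(OC)c(OC)c(OC)c3Oc3cc(OC)c(Oc4c(Oc5cc(OC)c(C=O)c(Oc6cc(OC)c(OC)c(OC)c6Oc6cc(OC)c(OC)c(OC)c6)c5)cc(OC)c(OC)c4OC)c(OC)c3)c(OC)c2)c(OC)c1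
F6 | step 17 | octamer phenol (free OH at F4, twenty OMe) | COc1cc(OC)c(Oc2cc(OC)c(Oc3cc(OC)c(OC)c(OC)c3Oc3cc(OC)c(Oc4c(Oc5cc(OC)c(O)c(Oc6cc(OC)c(OC)c(OC)c6Oc6cc(OC)c(OC)c(OC)c6)c5)cc(OC)c(OC)c4OC)c(OC)c3)c(OC)c2)c(OC)c1
F7 | step 4 | 5-bromo-1,2,3-trimethoxybenzene | COc1cc(Br)cc(OC)c1OC
F8 | step 4 | 6-bromo-2,3,4-trimethoxybenzaldehyde | COc1cc(Br)c(C=O)c(OC)c1OC
F9 | step 9 | methyl 4-methoxy-3-oxobutanoate | COCC(=O)CC(=O)OC
F10 | step 9 | methyl 2-diazo-4-methoxy-3-oxobutanoate | COCC(=O)C(=[N+]=[N-])C(=O)OC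
F11 | step 9 | methyl 4-methoxy-3-oxo-2-[Ar(D)-oxy]butanoate (racemic) | COc1cc(OC)c(Oc2cc(OC)c(Oc3cc(OC)c(OC)c(OC)c3Oc3cc(OC)c(OC(C(=O)OC)C(=O)COC)c(OC)c3)c(OC)c2)c(OC)c1
F12 | step 9 | methyl 3,4-dimethoxy-2-[Ar(D)-oxy]but-2-enoate (double-bond geometry not controlled and without consequence) | COc1cc(OC)c(Oc2cc(OC)c(Oc3cc(OC)c(OC)c(OC)c3Oc3cc(OC)c(OC(C(=O)OC)=C(OC)COC)c(OC)c3)c(OC)c2)c(OC)c1
F13 | step 9 | 3,4-dimethoxy-2-[Ar(D)-oxy]but-2-enoic acid | COc1cc(OC)c(Oc2cc(OC)c(Oc3cc(OC)c(OC)c(OC)c3Oc3cc(OC)c(OC(C(=O)O)=C(OC)COC)c(OC)c3)c(OC)c2)c(OC)c1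
F14 | step 9 | 3,4-dimethoxy-2-[Ar(D)-oxy]but-2-enoyl chloride | COc1cc(OC)c(Oc2cc(OC)c(Oc3cc(OC)c(OC)c(OC)c3Oc3cc(OC)c(OC(C(=O)Cl)=C(OC)COC)c(OC)c3)c(OC)c2)c(OC)c1
F15 | step 16 | silyl ynol ether Ar(F)–O–C≡C–SiMe3 | COc1cc(Oc2c(Oc3cc(OC#C[Si](C)(C)C)cc(OC)c3OC)cc(OC)c(OC)c2OC)cc(OC)c1OC
F16 | step 16 | 39 with a trimethylsilyl group at E3 | COc1cc(OC)c(Oc2cc(OC)c(Oc3cc(OC)c(OC)c(OC)c3Oc3cc(OC)c(Oc4c(Oc5cc(OC)c(OC)c(Oc6cc(OC)c(OC)c(OC)c6Oc6cc(OC)c(OC)c(OC)c6)c5)c([Si](C)(C)C)c(O)c(OC)c4OC)c(OC)c3)c(OC)c2)c(OC)c1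
F17 | step 18 | henicosaacetate of 40 | CC(=O)Oc1cc(OC(C)=O)c(Oc2cc(OC(C)=O)c(Oc3cc(OC(C)=O)c(OC(C)=O)c(OC(C)=O)c3Oc3cc(OC(C)=O)c(Oc4c(Oc5cc(OC(C)=O)c(OC(C)=O)c(Oc6cc(OC(C)=O)c(OC(C)=O)c(OC(C)=O)c6Oc6cc(OC(C)=O)c(OC(C)=O)c(OC(C)=O)c6)c5)cc(OC(C)=O)c(OC(C)=O)c4OC(C)=O)c(OC(C)=O)c3)c(OC(C)=O)c2)c(OC(C)=O)c1
A1 | alternative 1 | 2-bromo-3,4,5-trimethoxyphenyl ether of 28 (rings E to H, bromine at E1) | COc1cc(Oc2cc(OC)c(OC)c(Oc3cc(OC)c(OC)c(OC)c3Oc3cc(OC)c(OC)c(OC)c3)c2)c(Br)c(OC)c1OC
A2 | alternative 2 | 3-methoxy-4-[Ar(D)-oxy]-1,2-benzoquinone | COC5=C(Oc1c(OC)cc(Oc2c(Oc3c(OC)cc(Oc4c(OC)cc(OC)cc4OC)cc3OC)cc(OC)c(OC)c2OC)cc1OC)C=CC(=O)C5=O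
A3 | alternative 3 | 4-hydroxy-2,3-dimethoxy-4-{[Ar(F)-oxy]ethynyl}cyclobut-2-en-1-one (racemic) | COC1=C(OC)C(O)(C#COc2cc(OC)c(OC)c(Oc3cc(OC)c(OC)c(OC)c3Oc3cc(OC)c(OC)c(OC)c3)c2)C1=O
A4 | alternative 3 | 2,3-dimethoxy-5-[Ar(F)-oxy]-1,4-benzoquinone | COC1=C(OC)C(=O)C(Oc2cc(OC)c(OC)c(Oc3cc(OC)c(OC)c(OC)c3Oc3cc(OC)c(OC)c(OC)c3)c2)=CC1=O
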